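Two steps that start from the same partners can be compared without knowing their amounts. If target and isomer of the product both arise from starting material plus reagent, each forward rate is a rate constant times the same two amounts, and the amounts cancel in the comparison of the two rates. Each product may also return, at a rate proportional to its own amount, and the net rates then stand in another ratio. When both have stopped changing, each forward rate equals its backward rate, and the ratio of isomer to target is a ratio of constants with no amounts in it.

- delta: starting material 0.025 M; reagent 0.025 M; run made earlier
- flask: starting material 0.050 M; reagent 0.0250 M; time 10 d

- delta (time / h: isomer of the product / %, target / %): 2.50: 55.5, 12.4; 8.00: 66.7, 7.9; 15.0: 66.7, 7.8; 20.0: 66.8, 7.1; 30.0: 67.0, 7.5; 40.0: 66.7, 8.1; 50.0: 66.7, 8.1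

(readings scatter by 0.3 percentage points)

- the earlier runs were read with a standard deviation of 0.3 percentage points

* ratio of isomer of the product to target at 12 min
* ratio of isomer of the product to target at 10 d
* which of isomer of the product and target there is more of at 10 d

The delta run shows such a stop: from 8.00 h on, both columns stay flat within the scatter. Those readings give 8.62 for the plateau ratio, the amount of isomer over the amount of target once both have stopped changing, a reading that carries their scatter. The new flask holds a different charge, but the charges cancel, and its 10 d is far longer than the 8.00 h the delta run needed. This reckoning therefore expects the plateau ratio at the end of the flask, with more isomer than target.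

The early time is another matter. At 2.50 h the delta run reads a ratio of 4.48, less than the plateau ratio, and target stands at 12.4% before falling to 8.1%. Target thus stood above its later level and then gave way. At 12 min, long before that reading, this reckoning commits to a ratio under 4.48 and no closer.

The forecast gave 0.3 at the early time and, on the ground that “this ratio should not depend on concentration”, 8.6 at the end, with isomer of the product ahead.

The flask gives 0.717 at 12 min and 9.00 at 10 d, with isomer of the product ahead: 41.6% against 4.62% of the starting material charged.

    starting material + reagent ⇌ isomer of the product (K = 900 M⁻¹, k = 2.10 M⁻¹ min⁻¹)
    starting material + reagent ⇌ target (K = 100 M⁻¹, k = 4.00 M⁻¹ min⁻¹)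
    reagent ⇌ dormant form (K = 1.20, k = 0.0420 min⁻¹)

The forward rate of the isomer step over that of the target step stands at 0.53 at 0.0209 d and at 0.53 at 10.0 d, and target leads in the flask until 0.415 h, yet the flask ends at 9.00 beside the plateau ratio of 8.62 read from the delta run, the mark of kinetic against thermodynamic control. The neighbour flask with 0.062 M of reagent ends with 8.89% of target, from which the plateau ratio reckons 76.6% of isomer, and that flask holds 80.0%.

(The data were generated by integration on assumed constants; the scatter is artificial.)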